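**Plan**

The target is read as epicatechin-(4β→8)-epigallocatechin 3-O-gallate-(4β→8)-epicatechin-(4β→8)-catechin; the flavan units are called unit 1 to unit 4 from the top, and each has rings A (benzo), B (2-aryl) and C (pyran).
Retrosynthesis: after debenzylation, the bonds C4(unit 1)–C8(unit 2) and C4(unit 2)–C8(unit 3) are cut as flavan-4-yl cation/arene pairs; ring C of unit 3 is then cut across C2–C3 and C4–C4a, so unit 3 is built rather than taken from a flavanol.
Enabling feature: in unit 3 the aryl ether segment C4a=C8a–O1 together with C2 is a cationic 2-oxadiene (O-aryl oxocarbenium ion from symmetric 3,5-bis(benzyloxy)phenol and a 3,4-bis(benzyloxy)benzyl group), and C3=C4 is an (E)-enol acetate standing on C8 of catechin, polarised by that trioxygenated ring A so that C3 is the nucleophilic carbon.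
Forward: catechin → 8-(2-acetoxyvinyl)catechin; aryl benzyl ether → mixed trifluoroethyl acetal; a formal [4+2] builds ring C of unit 3 onto unit 4 (protected procyanidin B1); galloylated unit 2 and then unit 1 are joined at C8 of the top unit; hydrogenolysis.
Stereochemistry: units 1, 2 and 4 come from (−)-epicatechin, (−)-epigallocatechin and (+)-catechin; C2, C3 and C4 of unit 3 come from the key step (chiral counter-anion, endo-acetoxy approach, anti ring closure); the two later C4 centres come from attack trans to the C3 oxygen.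

Key step: step 7

Assumption: the sense of induction of the chiral phosphoramide in step 7 has to be assigned on the first run; the enantiomer of the catalyst that gives 14 is then used, because the stereocentres of unit 4 are too remote to bias the step.

**Route**

Step 1
Reactants: 1 (+)-catechin
Product: 2 5,7,3',4'-tetra-O-benzyl-(+)-catechin
Conditions: BnBr (4.4 equiv), K2CO3, DMF, 0 °C to rt
Reagents that add atoms: benzyl bromide, BrCc1ccccc1
Why: Williamson etherification under carbonate base alkylates only the four phenols, so the secondary 3-OH and the C2/C3 stereocentres of the chiral-pool material stay untouched.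

Step 2
Reactants: 2 5,7,3',4'-tetra-O-benzyl-(+)-catechin
Product: 3 8-bromo-5,7,3',4'-tetra-O-benzyl-(+)-catechin
Conditions: NBS (1.0 equiv), CH2Cl2, −78 °C to rt
Reagents that add atoms: N-bromosuccinimide, O=C1CCC(=O)N1Br
Why: Electrophilic aromatic bromination of the trioxygenated ring A goes to C8, the position preferred in benzylated flavan-3-ols, and thereby fixes the C8 attachment of unit 4.

Step 3
Reactants: 3 8-bromo-5,7,3',4'-tetra-O-benzyl-(+)-catechin; 4 (E)-2-(2-ethoxyvinyl)-4,4,5,5-tetramethyl-1,3,2-dioxaborolane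
Product: 6 8-(2-oxoethyl)-5,7,3',4'-tetra-O-benzyl-(+)-catechin, via enol ether 5 (not isolated)
Conditions: Pd(OAc)2 (5 mol %), SPhos (10 mol %), K3PO4, 1,4-dioxane/H2O, 80 °C; then 2 M HCl, THF, rt
Reagents that add atoms: water, O
Why: Suzuki–Miyaura coupling with a dialkylbiarylphosphine ligand suited to hindered electron-rich aryl bromides places the two-carbon unit on C8, and acid hydrolysis of the enol ether then releases the arylacetaldehyde.

Step 4
Reactants: 6 8-(2-oxoethyl)-5,7,3',4'-tetra-O-benzyl-(+)-catechin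
Product: 7 3-O-acetyl-8-[(E)-2-acetoxyvinyl]-5,7,3',4'-tetra-O-benzyl-(+)-catechin
Conditions: Ac2O (4 equiv), Et3N, DMAP (cat.), CH2Cl2, 0 °C to rt
Reagents that add atoms: acetic anhydride, CC(=O)OC(C)=O
Why: Base-mediated O-acetylation of the aryl-conjugated aldehyde enol (enol ester formation) and of the 3-OH should give mainly the (E)-enol acetate, because the (Z)-isomer presses the acetoxy group against the ortho oxygens of ring A, and any (Z)-isomer is removed by chromatography.

Step 5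
Reactants: 8 3,5-bis(benzyloxy)phenol; 9 3,4-bis(benzyloxy)benzyl chloride
Product: 10 1,3-bis(benzyloxy)-5-[3,4-bis(benzyloxy)benzyloxy]benzene
Conditions: K2CO3, DMF, 60 °C
Reagents that add atoms: none
Why: Williamson O-alkylation of the phenoxide by the primary benzylic chloride joins the future ring A and the C2–ring B carbon of unit 3 through O1.

Step 6
Reactants: 10 1,3-bis(benzyloxy)-5-[3,4-bis(benzyloxy)benzyloxy]benzene
Product: 11 [3,4-bis(benzyloxy)phenyl][3,5-bis(benzyloxy)phenoxy](2,2,2-trifluoroethoxy)methane (racemic mixed acetal)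
Conditions: DDQ (1.1 equiv), CF3CH2OH (10 equiv), 2,6-dichloropyridine, 4 Å MS, CH2Cl2, 0 °C
Reagents that add atoms: 2,2,2-trifluoroethanol, OCC(F)(F)F
Why: DDQ abstracts hydride from the benzylic CH2 that is activated by the para-benzyloxy group (the oxidation that cleaves 3,4-dialkoxybenzyl ethers, which leaves plain benzyl ethers alone), and under dry buffered conditions trifluoroethanol traps the oxocarbenium ion as the mixed acetal.

Step 7
Reactants: 11 [3,4-bis(benzyloxy)phenyl][3,5-bis(benzyloxy)phenoxy](2,2,2-trifluoroethoxy)methane; 7 3-O-acetyl-8-[(E)-2-acetoxyvinyl]-5,7,3',4'-tetra-O-benzyl-(+)-catechin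
Product: 14 3-O-acetyl-5,7,3',4'-tetra-O-benzylepicatechin-(4β→8)-3-O-acetyl-5,7,3',4'-tetra-O-benzylcatechin, via aryl oxocarbenium ion 12 (not isolated), via benzylic cation 13 (not isolated)
Conditions: 3,3'-bis(2,4,6-triisopropylphenyl)-1,1'-binaphthyl-2,2'-diyl N-triflylphosphoramide (10 mol %, using the enantiomer that leads to the 2R series in unit 3), 11 (1.2 equiv), 4 Å MS, CH2Cl2, −60 to −30 °C; Et3N quench
Reagents that add atoms: none
Why: Proposed new method: the chiral acid ionises the mixed acetal by loss of trifluoroethanol (the trifluoroethoxy group is the poorer oxocarbenium donor, so the (E)-O-aryl ion 12 should form and not an alkyl one), C2 of 12 is attacked by the acetoxy-bearing alkene carbon of 7, because the 5,7,8a-trioxygenated ring A of the catechin unit stabilises positive charge on the other carbon far better than an acetoxy group can, and the resulting para-quinone-methide-like cation 13 is captured by the ring carbon ortho to the ether oxygen, with loss of the proton that returns the catalyst. The closest known reaction type is the oxa-Povarov reaction (SnCl4-mediated formal inverse-electron-demand [4+2] of aryl oxocarbenium ions from aryl trifluoroethyl acetals with styrenes), together with chiral Brønsted acid catalysed Povarov reactions and chiral-anion-directed additions to oxocarbenium ions; neither a 2-acyloxystyrene partner nor absolute control has been shown for it. Ring C of unit 3 closes as a stepwise cationic [4+2] annulation, the second bond by intramolecular Friedel–Crafts alkylation (6-exo-trig with respect to the quinone-methide C4=C8 bond of 13). C2 is set by the phosphoramide anion, which ion-pairs with 12 and screens one face; C3 follows from the compact transition state in which the C2 aryl group of (E)-12 is outside, the small acetoxy group is endo over O1 and the bulky ortho-disubstituted catechin ring is exo, which with the (E)-alkene gives 2,3-cis; C4 is set in the closure, which should take place anti to the 3-acetoxy group (C3–H in the plane of the cation to avoid allylic strain, acetoxonium participation on the opposite face) and so gives 3,4-trans (4β). The step needs regioselectivity in the first bond and chemoselectivity against Friedel–Crafts attack at C6 of the catechin ring; the first is secured by the polarisation named above, the second by the higher nucleophilicity of the conjugated alkene, and the closure has no regiochemical choice because the two ortho carbons of the 3,5-bis(benzyloxy)phenoxy ring are equivalent.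

Step 8
Reactants: 14 3-O-acetyl-5,7,3',4'-tetra-O-benzylepicatechin-(4β→8)-3-O-acetyl-5,7,3',4'-tetra-O-benzylcatechin
Product: 15 5,7,3',4'-tetra-O-benzylepicatechin-(4β→8)-5,7,3',4'-tetra-O-benzylcatechin (octa-O-benzylprocyanidin B1)
Conditions: K2CO3 (0.2 equiv), MeOH/THF, 0 °C to rt
Reagents that add atoms: none
Why: Base-catalysed transesterification removes both acetates while benzyl ethers, the interflavan bond and all stereocentres are stable to mild methanolic carbonate, and minor diastereomers from step 7 can be removed at this stage.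

Step 9
Reactants: 16 (−)-epigallocatechin
Product: 17 5,7,3',4',5'-penta-O-benzyl-(−)-epigallocatechin
Conditions: BnBr (5.5 equiv), K2CO3, DMF, 0 °C to rt
Reagents that add atoms: benzyl bromide, BrCc1ccccc1
Why: Williamson etherification under carbonate base protects the five phenols and leaves the 3-OH free for the later galloylation.

Step 10
Reactants: 17 5,7,3',4',5'-penta-O-benzyl-(−)-epigallocatechin
Product: 18 5,7,3',4',5'-penta-O-benzyl-4β-(2-ethoxyethoxy)-(−)-epigallocatechin
Conditions: DDQ (1.5 equiv), 2-ethoxyethanol, CH2Cl2, rt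
Reagents that add atoms: 2-ethoxyethanol, CCOCCO
Why: DDQ hydride abstraction at C4, benzylic to the electron-rich ring A, gives the flavan-4-yl cation, which the alcohol traps trans to the 3-OH as a storable C4 leaving group (benzylic oxidation with alcohol capture).

Step 11
Reactants: 18 5,7,3',4',5'-penta-O-benzyl-4β-(2-ethoxyethoxy)-(−)-epigallocatechin; 19 3,4,5-tris(benzyloxy)benzoic acid
Product: 20 5,7,3',4',5'-penta-O-benzyl-4β-(2-ethoxyethoxy)-(−)-epigallocatechin 3-O-[3,4,5-tris(benzyloxy)benzoate]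
Conditions: DCC, DMAP, CH2Cl2, rt
Reagents that add atoms: none
Why: Steglich esterification acylates the only free hydroxyl, and the acid-labile 4-alkoxy group survives the neutral conditions.

Step 12
Reactants: 20 5,7,3',4',5'-penta-O-benzyl-4β-(2-ethoxyethoxy)-(−)-epigallocatechin 3-O-[3,4,5-tris(benzyloxy)benzoate]; 15 octa-O-benzylprocyanidin B1
Product: 21 5,7,3',4',5'-penta-O-benzyl-3-O-[3,4,5-tris(benzyloxy)benzoyl]epigallocatechin-(4β→8)-5,7,3',4'-tetra-O-benzylepicatechin-(4β→8)-5,7,3',4'-tetra-O-benzylcatechin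
Conditions: TMSOTf (0.2 equiv), 15 (2 equiv, excess recovered), CH2Cl2, −78 °C; Et3N quench
Reagents that add atoms: none
Why: Lewis-acid ionisation of the 4-alkoxy group gives the C4 cation, held on its α face as a dioxolanylium ion by the 3-O-galloyl group, so that C8 of the upper unit of 15 (the most reactive arene position of benzylated dimers) attacks from the β face and sets the 3,4-trans (4β→8) bond in a Friedel–Crafts-type flavan-4-yl coupling.

Step 13
Reactants: 22 (−)-epicatechin
Product: 23 5,7,3',4'-tetra-O-benzyl-(−)-epicatechin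
Conditions: BnBr (4.4 equiv), K2CO3, DMF, 0 °C to rt
Reagents that add atoms: benzyl bromide, BrCc1ccccc1
Why: Williamson etherification under carbonate base protects the four phenols only.

Step 14
Reactants: 23 5,7,3',4'-tetra-O-benzyl-(−)-epicatechin
Product: 24 5,7,3',4'-tetra-O-benzyl-4β-(2-ethoxyethoxy)-(−)-epicatechin
Conditions: DDQ (1.5 equiv), 2-ethoxyethanol, CH2Cl2, rt
Reagents that add atoms: 2-ethoxyethanol, CCOCCO
Why: DDQ oxidation at C4 with alcohol capture, as in step 10, activates unit 1 as an electrophile.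

Step 15
Reactants: 24 5,7,3',4'-tetra-O-benzyl-4β-(2-ethoxyethoxy)-(−)-epicatechin; 21 protected trimer
Product: 25 5,7,3',4'-tetra-O-benzylepicatechin-(4β→8)-5,7,3',4',5'-penta-O-benzyl-3-O-[3,4,5-tris(benzyloxy)benzoyl]epigallocatechin-(4β→8)-5,7,3',4'-tetra-O-benzylepicatechin-(4β→8)-5,7,3',4'-tetra-O-benzylcatechin
Conditions: TMSOTf (0.2 equiv), 21 (1.5 equiv, excess recovered), CH2Cl2, −78 °C; Et3N quench
Reagents that add atoms: none
Why: The same flavan-4-yl cation coupling joins unit 1 to C8 of the top unit of 21, and attack anti to the axial 3-OH of the 2,3-cis cation sets the 4β bond.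

Step 16
Reactants: 25 protected tetramer
Product: 26 epicatechin-(4β→8)-epigallocatechin 3-O-gallate-(4β→8)-epicatechin-(4β→8)-catechin (CNP0332815.1)
Conditions: H2 (1 atm), Pd(OH)2/C, THF/MeOH/H2O, rt
Reagents that add atoms: none
Why: Hydrogenolysis cleaves all twenty benzyl ethers under neutral conditions that leave the gallate ester, the acid-labile interflavan bonds and every stereocentre untouched.

**Compound list**

1 | (+)-catechin, (2R,3S) | O[C@H]1Cc2c(O)cc(O)cc2O[C@@H]1c1ccc(O)c(O)c1 | starting material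
2 | 5,7,3',4'-tetra-O-benzyl-(+)-catechin | O[C@H]1Cc2c(OCc3ccccc3)cc(OCc3ccccc3)cc2O[C@@H]1c1ccc(OCc2ccccc2)c(OCc2ccccc2)c1 | intermediate
3 | 8-bromo-5,7,3',4'-tetra-O-benzyl-(+)-catechin | O[C@H]1Cc2c(OCc3ccccc3)cc(OCc3ccccc3)c(Br)c2O[C@@H]1c1ccc(OCc2ccccc2)c(OCc2ccccc2)c1 | intermediate
4 | (E)-2-(2-ethoxyvinyl)-4,4,5,5-tetramethyl-1,3,2-dioxaborolane | CCO/C=C/B1OC(C)(C)C(C)(C)O1 | starting material
5 | 8-[(E)-2-ethoxyvinyl]-5,7,3',4'-tetra-O-benzyl-(+)-catechin | O[C@H]1Cc2c(OCc3ccccc3)cc(OCc3ccccc3)c(/C=C/OCC)c2O[C@@H]1c1ccc(OCc2ccccc2)c(OCc2ccccc2)c1 | intermediate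
6 | 8-(2-oxoethyl)-5,7,3',4'-tetra-O-benzyl-(+)-catechin | O[C@H]1Cc2c(OCc3ccccc3)cc(OCc3ccccc3)c(CC=O)c2O[C@@H]1c1ccc(OCc2ccccc2)c(OCc2ccccc2)c1 | intermediate
7 | 3-O-acetyl-8-[(E)-2-acetoxyvinyl]-5,7,3',4'-tetra-O-benzyl-(+)-catechin | CC(=O)O[C@H]1Cc2c(OCc3ccccc3)cc(OCc3ccccc3)c(/C=C/OC(C)=O)c2O[C@@H]1c1ccc(OCc2ccccc2)c(OCc2ccccc2)c1 | intermediate
8 | 3,5-bis(benzyloxy)phenol | Oc1cc(OCc2ccccc2)cc(OCc2ccccc2)c1 | starting material
9 | 3,4-bis(benzyloxy)benzyl chloride | ClCc1ccc(OCc2ccccc2)c(OCc2ccccc2)c1 | starting material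
10 | 1,3-bis(benzyloxy)-5-[3,4-bis(benzyloxy)benzyloxy]benzene | C(Oc1cc(OCc2ccccc2)cc(OCc2ccccc2)c1)c1ccc(OCc2ccccc2)c(OCc2ccccc2)c1 | intermediate
11 | [3,4-bis(benzyloxy)phenyl][3,5-bis(benzyloxy)phenoxy](2,2,2-trifluoroethoxy)methane, racemic | FC(F)(F)COC(Oc1cc(OCc2ccccc2)cc(OCc2ccccc2)c1)c1ccc(OCc2ccccc2)c(OCc2ccccc2)c1 | intermediate
12 | (E)-O-[3,5-bis(benzyloxy)phenyl] 3,4-bis(benzyloxy)benzylidene oxocarbenium ion | c1c(OCc2ccccc2)cc(OCc2ccccc2)cc1/[O+]=C/c1ccc(OCc2ccccc2)c(OCc2ccccc2)c1 | intermediate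
13 | open-chain benzylic cation after C2–C3 bond formation, C2 and C3 of unit 3 configured as in 14 | c1c(OCc2ccccc2)cc(OCc2ccccc2)cc1O[C@H](c1ccc(OCc2ccccc2)c(OCc2ccccc2)c1)[C@H](OC(C)=O)[CH+]c1c(OCc3ccccc3)cc(OCc3ccccc3)c2c1O[C@H](c1ccc(OCc3ccccc3)c(OCc3ccccc3)c1)[C@@H](OC(C)=O)C2 | intermediate
14 | 3-O-acetyl-5,7,3',4'-tetra-O-benzylepicatechin-(4β→8)-3-O-acetyl-5,7,3',4'-tetra-O-benzylcatechin | c1c(OCc3ccccc3)cc(OCc3ccccc3)c2c1O[C@H](c1ccc(OCc3ccccc3)c(OCc3ccccc3)c1)[C@H](OC(C)=O)[C@H]2c1c(OCc3ccccc3)cc(OCc3ccccc3)c2c1O[C@H](c1ccc(OCc3ccccc3)c(OCc3ccccc3)c1)[C@@H](OC(C)=O)C2 | intermediate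
15 | 5,7,3',4'-tetra-O-benzylepicatechin-(4β→8)-5,7,3',4'-tetra-O-benzylcatechin (octa-O-benzylprocyanidin B1) | c1c(OCc3ccccc3)cc(OCc3ccccc3)c2c1O[C@H](c1ccc(OCc3ccccc3)c(OCc3ccccc3)c1)[C@H](O)[C@H]2c1c(OCc3ccccc3)cc(OCc3ccccc3)c2c1O[C@H](c1ccc(OCc3ccccc3)c(OCc3ccccc3)c1)[C@@H](O)C2 | intermediate
16 | (−)-epigallocatechin, (2R,3R) | O[C@@H]1Cc2c(O)cc(O)cc2O[C@@H]1c1cc(O)c(O)c(O)c1 | starting material
17 | 5,7,3',4',5'-penta-O-benzyl-(−)-epigallocatechin | O[C@@H]1Cc2c(OCc3ccccc3)cc(OCc3ccccc3)cc2O[C@@H]1c1cc(OCc2ccccc2)c(OCc2ccccc2)c(OCc2ccccc2)c1 | intermediate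
18 | 5,7,3',4',5'-penta-O-benzyl-4β-(2-ethoxyethoxy)-(−)-epigallocatechin (2,3-cis-3,4-trans) | O[C@@H]1[C@@H](OCCOCC)c2c(OCc3ccccc3)cc(OCc3ccccc3)cc2O[C@@H]1c1cc(OCc2ccccc2)c(OCc2ccccc2)c(OCc2ccccc2)c1 | intermediate
19 | 3,4,5-tris(benzyloxy)benzoic acid | OC(=O)c1cc(OCc2ccccc2)c(OCc2ccccc2)c(OCc2ccccc2)c1 | starting material
20 | 5,7,3',4',5'-penta-O-benzyl-4β-(2-ethoxyethoxy)-(−)-epigallocatechin 3-O-[3,4,5-tris(benzyloxy)benzoate] | O=C(O[C@@H]1[C@@H](OCCOCC)c2c(OCc3ccccc3)cc(OCc3ccccc3)cc2O[C@@H]1c1cc(OCc2ccccc2)c(OCc2ccccc2)c(OCc2ccccc2)c1)c1cc(OCc2ccccc2)c(OCc2ccccc2)c(OCc2ccccc2)c1 | intermediate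
21 | 5,7,3',4',5'-penta-O-benzyl-3-O-[3,4,5-tris(benzyloxy)benzoyl]epigallocatechin-(4β→8)-5,7,3',4'-tetra-O-benzylepicatechin-(4β→8)-5,7,3',4'-tetra-O-benzylcatechin | O=C(O[C@@H]1[C@@H](c2c(OCc5ccccc5)cc(OCc5ccccc5)c3c2O[C@H](c2ccc(OCc5ccccc5)c(OCc5ccccc5)c2)[C@H](O)[C@H]3c2c(OCc5ccccc5)cc(OCc5ccccc5)c3c2O[C@H](c2ccc(OCc5ccccc5)c(OCc5ccccc5)c2)[C@@H](O)C3)c2c(OCc5ccccc5)cc(OCc5ccccc5)cc2O[C@@H]1c1cc(OCc5ccccc5)c(OCc5ccccc5)c(OCc5ccccc5)c1)c1cc(OCc5ccccc5)c(OCc5ccccc5)c(OCc5ccccc5)c1 | intermediate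
22 | (−)-epicatechin, (2R,3R) | O[C@@H]1Cc2c(O)cc(O)cc2O[C@@H]1c1ccc(O)c(O)c1 | starting material
23 | 5,7,3',4'-tetra-O-benzyl-(−)-epicatechin | O[C@@H]1Cc2c(OCc3ccccc3)cc(OCc3ccccc3)cc2O[C@@H]1c1ccc(OCc2ccccc2)c(OCc2ccccc2)c1 | intermediate
24 | 5,7,3',4'-tetra-O-benzyl-4β-(2-ethoxyethoxy)-(−)-epicatechin (2,3-cis-3,4-trans) | O[C@@H]1[C@@H](OCCOCC)c2c(OCc3ccccc3)cc(OCc3ccccc3)cc2O[C@@H]1c1ccc(OCc2ccccc2)c(OCc2ccccc2)c1 | intermediate
25 | icosa-O-benzyl target: 5,7,3',4'-tetra-O-benzylepicatechin-(4β→8)-5,7,3',4',5'-penta-O-benzyl-3-O-[3,4,5-tris(benzyloxy)benzoyl]epigallocatechin-(4β→8)-5,7,3',4'-tetra-O-benzylepicatechin-(4β→8)-5,7,3',4'-tetra-O-benzylcatechin | O=C(O[C@@H]1[C@@H](c2c(OCc5ccccc5)cc(OCc5ccccc5)c3c2O[C@H](c2ccc(OCc5ccccc5)c(OCc5ccccc5)c2)[C@H](O)[C@H]3c2c(OCc5ccccc5)cc(OCc5ccccc5)c3c2O[C@H](c2ccc(OCc5ccccc5)c(OCc5ccccc5)c2)[C@@H](O)C3)c2c(OCc5ccccc5)cc(OCc5ccccc5)c([C@H]3c4c(OCc5ccccc5)cc(OCc5ccccc5)cc4O[C@H](c4ccc(OCc5ccccc5)c(OCc5ccccc5)c4)[C@@H]3O)c2O[C@@H]1c1cc(OCc5ccccc5)c(OCc5ccccc5)c(OCc5ccccc5)c1)c1cc(OCc5ccccc5)c(OCc5ccccc5)c(OCc5ccccc5)c1 | intermediate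
26 | epicatechin-(4β→8)-epigallocatechin 3-O-gallate-(4β→8)-epicatechin-(4β→8)-catechin (CNP0332815.1) | O=C(O[C@@H]1[C@@H](c2c(O)cc(O)c3c2O[C@H](c2ccc(O)c(O)c2)[C@H](O)[C@H]3c2c(O)cc(O)c3c2O[C@H](c2ccc(O)c(O)c2)[C@@H](O)C3)c2c(O)cc(O)c([C@H]3c4c(O)cc(O)cc4O[C@H](c4ccc(O)c(O)c4)[C@@H]3O)c2O[C@@H]1c1cc(O)c(O)c(O)c1)c1cc(O)c(O)c(O)c1 | target

**Step count and risks**

Total step count: 16. Longest linear sequence: 9 steps (steps 1, 2, 3, 4, 7, 8, 12, 15 and 16, from (+)-catechin).

Steps most likely to fail: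

Step 7 (bears the label). What may go wrong: the counter-anion may control the face of C2 too weakly; the acetoxy group may take the exo instead of the endo position and lead into the 2,3-trans series; the oxocarbenium ion may attack C6 of the catechin ring; or the acid may oligomerise the electron-rich enol acetate. The fallback uses known chemistry and sets out from compound 2. Compound 2 is taken in excess as the nucleophile towards electrophile 24 (steps 13 and 14 are then run first) with TMSOTf in CH2Cl2 at −78 °C. The flavan-4-yl cation from 24 is attacked by C8 of 2 trans to the 3-hydroxy group, a flavan-4-yl cation/arene coupling of the well-precedented type. The fallback comes back to the route at compound 15 and makes no compound outside the list (F0).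

Step 6. What may go wrong: over-oxidation of the acetal; Friedel–Crafts capture of the oxocarbenium ion by a second trioxygenated ring in place of trifluoroethanol; or ionisation and hydrolysis of the labile acetal during isolation. The fallback avoids the oxidation and sets out from compound 8. Commercial 3,4-bis(benzyloxy)benzaldehyde is acetalised with trimethyl(2,2,2-trifluoroethoxy)silane and catalytic TMSOTf to 3,4-bis(benzyloxy)benzaldehyde bis(2,2,2-trifluoroethyl) acetal F1. Acetyl chloride with catalytic ZnCl2 converts this into α-chloro-3,4-bis(benzyloxy)benzyl 2,2,2-trifluoroethyl ether F2. The sodium salt of 8 (NaH, THF, 0 °C) is then O-alkylated by F2, which comes back to the route at compound 11.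

Step 15. What may go wrong: self-condensation of the electrophile through its own free C8; competing attack at the C6 positions of the trimer; or acid-induced scrambling of the interflavan bonds on prolonged reaction, all at the expense of the most valuable intermediate. The fallback blocks the electrophile and sets out from compound 23. NBS gives 8-bromo-5,7,3',4'-tetra-O-benzyl-(−)-epicatechin F3, and DDQ with 2-ethoxyethanol gives 8-bromo-5,7,3',4'-tetra-O-benzyl-4β-(2-ethoxyethoxy)-(−)-epicatechin F4. F4 cannot act as a nucleophile at C8, so it can be used in excess over 21 (TMSOTf, CH2Cl2, −78 °C) to give the 8-bromo derivative of the protected tetramer F5. Hydrogenolysis over Pd(OH)2/C removes the bromine together with the benzyl groups, and the fallback comes back to the route at compound 26.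

Further compounds
F0 | step 7 | none | none
F1 | step 6 | 3,4-bis(benzyloxy)benzaldehyde bis(2,2,2-trifluoroethyl) acetal | FC(F)(F)COC(OCC(F)(F)F)c1ccc(OCc2ccccc2)c(OCc2ccccc2)c1
F2 | step 6 | α-chloro-3,4-bis(benzyloxy)benzyl 2,2,2-trifluoroethyl ether, racemic | FC(F)(F)COC(Cl)c1ccc(OCc2ccccc2)c(OCc2ccccc2)c1
F3 | step 15 | 8-bromo-5,7,3',4'-tetra-O-benzyl-(−)-epicatechin | O[C@@H]1Cc2c(OCc3ccccc3)cc(OCc3ccccc3)c(Br)c2O[C@@H]1c1ccc(OCc2ccccc2)c(OCc2ccccc2)c1
F4 | step 15 | 8-bromo-5,7,3',4'-tetra-O-benzyl-4β-(2-ethoxyethoxy)-(−)-epicatechin | O[C@@H]1[C@@H](OCCOCC)c2c(OCc3ccccc3)cc(OCc3ccccc3)c(Br)c2O[C@@H]1c1ccc(OCc2ccccc2)c(OCc2ccccc2)c1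
F5 | step 15 | 8-bromo derivative (top unit) of protected tetramer 25 | O=C(O[C@@H]1[C@@H](c2c(OCc5ccccc5)cc(OCc5ccccc5)c3c2O[C@H](c2ccc(OCc5ccccc5)c(OCc5ccccc5)c2)[C@H](O)[C@H]3c2c(OCc5ccccc5)cc(OCc5ccccc5)c3c2O[C@H](c2ccc(OCc5ccccc5)c(OCc5ccccc5)c2)[C@@H](O)C3)c2c(OCc5ccccc5)cc(OCc5ccccc5)c([C@H]3c4c(OCc5ccccc5)cc(OCc5ccccc5)c(Br)c4O[C@H](c4ccc(OCc5ccccc5)c(OCc5ccccc5)c4)[C@@H]3O)c2O[C@@H]1c1cc(OCc5ccccc5)c(OCc5ccccc5)c(OCc5ccccc5)c1)c1cc(OCc5ccccc5)c(OCc5ccccc5)c(OCc5ccccc5)c1
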